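**Retrosynthetic overview**
1. Target 9 ⇒ 3,5,6,7,8,2',5'-heptamethoxyflavone 7 by chelation-controlled cleavage of the 5-O-methyl group only.
2. 7 ⇒ flavonol 6 by O-methylation of the 3-OH.
3. 6 ⇒ 2'-hydroxychalcone 4 by Algar–Flynn–Oyamada oxidative cyclisation (O1–C2 bond and C3–OH in one operation).
4. 4 ⇒ acetophenone 1 + aldehyde 2 by Claisen–Schmidt condensation.
5. Ring order: rings A and B are bought fully oxygenated; only the pyranone ring C is built (step 2).

Assumption: the target has no stereocentre or stereogenic axis, so it is achiral and needs no enantiocontrol; 2'-hydroxy-3',4',5',6'-tetramethoxyacetophenone (1) is taken as a catalogue compound.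

**Step 1**
Reactants: 1 2'-hydroxy-3',4',5',6'-tetramethoxyacetophenone; 2 2,5-dimethoxybenzaldehyde
Product: 4 (E)-2'-hydroxy-2,5,3',4',5',6'-hexamethoxychalcone, via aldol adduct 3 (not isolated)
Conditions: KOH (50% aq., 5 equiv), EtOH, 0 °C → rt, 24 h; then 2 M HCl to pH 3
Reagents that add atoms: none
Why: Claisen–Schmidt aldol condensation, in which the potassium enolate of the methyl ketone adds to the non-enolisable aldehyde and aldol 3 loses water by E1cB to give the thermodynamically favoured (E)-enone, so no stereocentre remains.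

**Step 2**
Reactants: 4 (E)-2'-hydroxy-2,5,3',4',5',6'-hexamethoxychalcone
Product: 6 3-hydroxy-5,6,7,8,2',5'-hexamethoxyflavone, via trans-dihydroflavonol 5 (not isolated)
Conditions: H2O2 (30% aq., 6 equiv), NaOH (2 M aq.), MeOH, 0 °C → rt, 16 h; then 2 M HCl
Reagents that add atoms: hydrogen peroxide, OO
Why: Algar–Flynn–Oyamada reaction, in which the phenoxide closes onto the enone β-carbon while the enolate is hydroxylated by H2O2 to give trans-dihydroflavonol 5, which alkaline peroxide dehydrogenates to the flavonol, erasing both transient stereocentres.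

**Step 3**
Reactants: 6 3-hydroxy-5,6,7,8,2',5'-hexamethoxyflavone
Product: 7 3,5,6,7,8,2',5'-heptamethoxyflavone
Conditions: MeI (1.5 equiv), K2CO3 (2 equiv), acetone, reflux, 6 h
Reagents that add atoms: iodomethane (MeI), CI
Why: Williamson ether synthesis (SN2 O-methylation) at the only free hydroxyl, the 3-OH, with no stereocentre formed.

**Step 4**
Reactants: 7 3,5,6,7,8,2',5'-heptamethoxyflavone
Product: 9 grantioidinin (5-hydroxy-3,6,7,8,2',5'-hexamethoxyflavone), via aryloxydichloroborane 8 (not isolated)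
Conditions: BCl3 (1 M in CH2Cl2, 1.5 equiv), CH2Cl2, −78 → 0 °C, 1 h; then H2O, 0 °C
Reagents that add atoms: none
Why: Chelation-controlled Lewis-acid ether cleavage, in which BCl3 bridges the C4 carbonyl and the peri 5-methoxy oxygen in a six-membered chelate, chloride removes that methyl as CH3Cl, and hydrolysis of 8 frees the 5-OH while the other methoxy groups stay intact; no stereocentre is involved.

**Compound list**
1 | 2'-hydroxy-3',4',5',6'-tetramethoxyacetophenone [1-(2-hydroxy-3,4,5,6-tetramethoxyphenyl)ethan-1-one] | CC(=O)c1c(O)c(OC)c(OC)c(OC)c1OC | starting material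
2 | 2,5-dimethoxybenzaldehyde | COc1ccc(OC)c(C=O)c1 | starting material
3 | aldol adduct, racemic 3-(2,5-dimethoxyphenyl)-3-hydroxy-1-(2-hydroxy-3,4,5,6-tetramethoxyphenyl)propan-1-one | COc1ccc(OC)c(C(O)CC(=O)c2c(O)c(OC)c(OC)c(OC)c2OC)c1 | intermediate
4 | (E)-2'-hydroxy-2,5,3',4',5',6'-hexamethoxychalcone [(E)-3-(2,5-dimethoxyphenyl)-1-(2-hydroxy-3,4,5,6-tetramethoxyphenyl)prop-2-en-1-one] | COc1ccc(OC)c(/C=C/C(=O)c2c(O)c(OC)c(OC)c(OC)c2OC)c1 | intermediate
5 | trans-dihydroflavonol, racemic (2R*,3R*)-2-(2,5-dimethoxyphenyl)-3-hydroxy-5,6,7,8-tetramethoxychroman-4-one (one enantiomer drawn) | COc1ccc(OC)c(c1)[C@@H]2[C@@H](O)C(=O)c3c(O2)c(OC)c(OC)c(OC)c3OC | intermediate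
6 | 3-hydroxy-5,6,7,8,2',5'-hexamethoxyflavone [2-(2,5-dimethoxyphenyl)-3-hydroxy-5,6,7,8-tetramethoxy-4H-chromen-4-one] | COc1ccc(OC)c(-c2oc3c(OC)c(OC)c(OC)c(OC)c3c(=O)c2O)c1 | intermediate
7 | 3,5,6,7,8,2',5'-heptamethoxyflavone | COc1ccc(OC)c(-c2oc3c(OC)c(OC)c(OC)c(OC)c3c(=O)c2OC)c1 | intermediate
8 | aryloxydichloroborane, 5-O-dichloroboryl derivative of the target | COc1ccc(OC)c(-c2oc3c(OC)c(OC)c(OC)c(OB(Cl)Cl)c3c(=O)c2OC)c1 | intermediate
9 | grantioidinin, 5-hydroxy-3,6,7,8,2',5'-hexamethoxyflavone (achiral) | COc1ccc(OC)c(-c2oc3c(OC)c(OC)c(OC)c(O)c3c(=O)c2OC)c1 | target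

**Total step count:** 4
**Longest linear sequence:** 4 steps (1 → 4 → 6 → 7 → 9)

**Three steps most likely to fail, each with a fallback**

Step 2 is the weakest. The 6'-methoxy group twists the enone out of plane and can divert the Algar–Flynn–Oyamada reaction to the aurone (five-membered closure at the α-carbon). The fallback sets out from chalcone 4 and comes back at flavonol 6. Oxidative cyclisation of 4 with catalytic I2 in DMSO at 130 °C gives 5,6,7,8,2',5'-hexamethoxyflavone F1, where only six-membered closure is possible. Dimethyldioxirane (acetone/CH2Cl2, 0 °C → rt) epoxidises the C2=C3 bond to racemic 5,6,7,8,2',5'-hexamethoxyflavone 2,3-epoxide F2. Catalytic p-TsOH in CH2Cl2 then isomerises F2 to 6.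

Step 4 is next. BCl3 may also cleave the 3-methoxy group (five-membered chelate with the C4 carbonyl) or over-cleave at C6. The fallback sets out from flavonol 6 and comes back at target 9 by inverting the order of methylation and demethylation. AlCl3 (3 equiv) in MeCN at 60 °C, then dilute HCl, cleaves the only carbonyl-flanking methyl ether in 6 and gives 3,5-dihydroxy-6,7,8,2',5'-pentamethoxyflavone F3. MeI (1.05 equiv) with K2CO3 in acetone at rt then methylates the 3-OH only, because the 5-OH is locked in a strong hydrogen bond to the C4 carbonyl, and delivers 9.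

Step 1 is the third. The ketone is flanked by OH and OMe and sits as a phenoxide, so the condensation can stall or leak to the 5-methoxyflavanone. The fallback sets out from 1 and comes back at chalcone 4 by masking the phenol first. MOMCl and NaH in DMF (0 °C) give 2'-(methoxymethoxy)-3',4',5',6'-tetramethoxyacetophenone F4. Its enolate, now free of the phenoxide charge, condenses with 2 (KOH, EtOH, rt) to (E)-2'-(methoxymethoxy)-2,5,3',4',5',6'-hexamethoxychalcone F5. HCl in MeOH at 40 °C removes the MOM group and gives 4.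

**Further compounds**
F1 | step 2 | 5,6,7,8,2',5'-hexamethoxyflavone | COc1ccc(OC)c(-c2cc(=O)c3c(OC)c(OC)c(OC)c(OC)c3o2)c1
F2 | step 2 | racemic 5,6,7,8,2',5'-hexamethoxyflavone 2,3-epoxide (cis-fused, one enantiomer drawn) | COc1ccc(OC)c(c1)[C@@]23O[C@@H]2C(=O)c4c(OC)c(OC)c(OC)c(OC)c4O3
F3 | step 4 | 3,5-dihydroxy-6,7,8,2',5'-pentamethoxyflavone | COc1ccc(OC)c(-c2oc3c(OC)c(OC)c(OC)c(O)c3c(=O)c2O)c1
F4 | step 1 | 2'-(methoxymethoxy)-3',4',5',6'-tetramethoxyacetophenone | CC(=O)c1c(OCOC)c(OC)c(OC)c(OC)c1OC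
F5 | step 1 | (E)-2'-(methoxymethoxy)-2,5,3',4',5',6'-hexamethoxychalcone | COCOc1c(OC)c(OC)c(OC)c(OC)c1C(=O)/C=C/c1cc(OC)ccc1OC
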